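The target is a 3-aryloxycoumarin whose upper pyranone ring (O1, C2, C3, C4, C4a, C8a) carries the umbelliferyl ether oxygen on C3. The route disconnects the C3=C4 double bond of that ring: with the O1–C2 ester and the C3–O ether set beforehand, this alkene can be closed by a neutral ruthenium catalyst that leaves both lactones and the aryl ether untouched. One ring-closing metathesis between the vinyl group on C4a and the methylene of a 2-aryloxyacrylate therefore closes the lactone with its C3 oxygen already in place. The precursor is aryl ester 14, assembled from a silyl-protected 2-vinylphenol (from vanillin) and 2-(umbelliferyloxy)acrylic acid (from umbelliferone and diethyl bromomalonate).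

Key step: step 9

Remark: the target is achiral and all its double bonds are endocyclic, so no stereodescriptor is needed. Coumarin locants (O1, C2, C3, C4, C4a, C5 to C8, C8a) refer to the upper ring system and primed locants to the umbelliferone unit.

Step 1
Reactants: 1 vanillin
Product: 2 4-(tert-butyldimethylsilyloxy)-3-methoxybenzaldehyde
Conditions: TBSCl, imidazole, DMF, rt
Reagents that add atoms: tert-butyldimethylsilyl chloride, CC(C)(C)[Si](C)(C)Cl
Why: Silyl ether protection of the only phenol with TBSCl/imidazole is routine and the aldehyde is inert to it.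

Step 2
Reactants: 2 4-(tert-butyldimethylsilyloxy)-3-methoxybenzaldehyde
Product: 4 4-(tert-butyldimethylsilyloxy)-3-methoxyphenol, via aryl formate 3 (not isolated)
Conditions: mCPBA, CH2Cl2, 0 °C to rt; then Et3N, MeOH, rt
Reagents that add atoms: mCPBA, O=C(OO)c1cccc(Cl)c1
Why: In this Baeyer-Villiger (Dakin-type) oxidation the electron-rich aryl group para to the silyloxy substituent migrates to give formate 3, which amine-catalysed methanolysis should cleave at room temperature without touching the aryl silyl ether.

Step 3
Reactants: 4 4-(tert-butyldimethylsilyloxy)-3-methoxyphenol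
Product: 6 5-(tert-butyldimethylsilyloxy)-2-hydroxy-4-methoxybenzaldehyde, via hydroxymethylphenol 5 (not isolated)
Conditions: MgCl2, Et3N, (CH2O)n, MeCN, reflux; then cold 1 M HCl
Reagents that add atoms: paraformaldehyde (as formaldehyde), C=O
Why: In this magnesium-phenoxide-directed ortho-formylation (Casnati-Skattebol reaction) the chelated phenoxide is hydroxymethylated at the open ortho position para to the methoxy group, the other ortho site being flanked by OH and OMe, and a second formaldehyde oxidises the benzylic alkoxide 5 by hydride transfer.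

Step 4
Reactants: 6 5-(tert-butyldimethylsilyloxy)-2-hydroxy-4-methoxybenzaldehyde
Product: 7 4-(tert-butyldimethylsilyloxy)-5-methoxy-2-vinylphenol
Conditions: Ph3PCH3Br (2.5 equiv), NaN(SiMe3)2 (2.4 equiv), THF, 0 °C; then 6, 0 °C to rt
Reagents that add atoms: methyltriphenylphosphonium bromide, C[P+](c1ccccc1)(c1ccccc1)c1ccccc1.[Br-]
Why: Wittig methylenation of a salicylaldehyde with excess preformed ylide (one equivalent is held by the phenol, the next olefinates) is the standard entry to 2-vinylphenols, and the non-nucleophilic ylide should leave the aryl silyl ether alone.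

Step 5
Reactants: 8 umbelliferone; 9 diethyl bromomalonate
Product: 10 diethyl 2-[(2-oxo-2H-chromen-7-yl)oxy]malonate
Conditions: K2CO3, acetone, reflux
Reagents that add atoms: none
Why: Williamson-type SN2 O-alkylation of the acidic 7-hydroxycoumarin by the doubly activated bromide should proceed with K2CO3, a base too weak to open the lactone.

Step 6
Reactants: 10 diethyl 2-[(2-oxo-2H-chromen-7-yl)oxy]malonate
Product: 11 2-[(2-oxo-2H-chromen-7-yl)oxy]malonic acid
Conditions: LiOH (3.5 equiv), THF/H2O, 0 °C to rt; then 2 M HCl, 0 °C, extraction without heating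
Reagents that add atoms: lithium hydroxide, [Li+].[OH-]
Why: Saponification of the two activated ethyl esters gives the dicarboxylate, and cold acidification should liberate the malonic acid and reclose any lactone opened to the cis-coumarinate, with the isolation kept cold to avoid decarboxylation.

Step 7
Reactants: 11 2-[(2-oxo-2H-chromen-7-yl)oxy]malonic acid
Product: 13 2-[(2-oxo-2H-chromen-7-yl)oxy]acrylic acid, via Mannich base 12 (not isolated)
Conditions: Et2NH (1.5 equiv), (CH2O)n (2 equiv), EtOAc, rt then reflux; then 1 M HCl wash
Reagents that add atoms: paraformaldehyde (as formaldehyde), C=O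
Why: Mannich aminomethylation at the acidic malonic C-H followed by decarboxylative loss of diethylamine (the Mannich-type decarboxylative methylenation of monosubstituted malonic acids) should give the 2-substituted acrylic acid directly, so no ester hydrolysis is needed afterwards.

Step 8
Reactants: 7 4-(tert-butyldimethylsilyloxy)-5-methoxy-2-vinylphenol; 13 2-[(2-oxo-2H-chromen-7-yl)oxy]acrylic acid
Product: 14 4-(tert-butyldimethylsilyloxy)-5-methoxy-2-vinylphenyl 2-[(2-oxo-2H-chromen-7-yl)oxy]acrylate
Conditions: DCC (1.1 equiv), DMAP (0.1 equiv), CH2Cl2, 0 °C to rt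
Reagents that add atoms: none
Why: Steglich esterification through the acylpyridinium ion should acylate the ortho-substituted phenol under neutral conditions that neither polymerise the acid-sensitive vinylphenol nor open the coumarin.

Step 9
Reactants: 14 4-(tert-butyldimethylsilyloxy)-5-methoxy-2-vinylphenyl 2-[(2-oxo-2H-chromen-7-yl)oxy]acrylate
Product: 15 6-(tert-butyldimethylsilyloxy)-7-methoxy-3-[(2-oxo-2H-chromen-7-yl)oxy]-2H-chromen-2-one
Conditions: second-generation Hoveyda-Grubbs catalyst RuCl2(H2IMes)(=CH-C6H4-2-OiPr) (10 mol %), toluene (0.005 M), 80 °C, argon sparge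
Reagents that add atoms: none
Why: The catalyst first exchanges its alkylidene onto the unhindered, electron-rich styrene on C4a, and the resulting ruthenium benzylidene adds across the neighbouring CH2=C(OAr) unit in an intramolecular [2+2] cycloaddition with ruthenium at the terminal CH2, after which cycloreversion of the ruthenacyclobutane forms C3=C4 and a ruthenium methylidene that carries the chain while ethene is swept out. The closest known reaction types are the ring-closing metathesis of 2-vinylphenyl acrylates and methacrylates to coumarins and of 2-alkoxyacrylate esters to 2-alkoxy unsaturated lactones. The pyranone ring (O1, C2, C3, C4, C4a, C8a) is closed as a six-membered ring by ring-closing metathesis at C3=C4, helped by the aryl ester and the arene, which hold the two alkenes close, and by the conjugation gained in the coumarin. No stereocenter is created and the ring enforces the cis geometry of the new alkene. The step needs chemoselectivity for the two terminal alkenes: the C3'=C4' bond of the lower coumarin is endocyclic, conjugated and cis-disubstituted and should not be opened, loading on the acrylate carbon that bears oxygen would require a fully substituted ruthenium carbene and is sterically disfavoured, and styrene dimerisation is held back by high dilution.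

Step 10
Reactants: 15 6-(tert-butyldimethylsilyloxy)-7-methoxy-3-[(2-oxo-2H-chromen-7-yl)oxy]-2H-chromen-2-one
Product: 16 6-hydroxy-7-methoxy-3-[(2-oxo-2H-chromen-7-yl)oxy]-2H-chromen-2-one
Conditions: Bu4NF (1.1 equiv), AcOH (1.2 equiv), THF, 0 °C
Reagents that add atoms: none
Why: Fluoride-induced desilylation of the aryl silyl ether should release the C6 phenol, and the acetic acid buffer keeps the medium from becoming basic enough to open either lactone or disturb the C3 aryl ether.

Compound list
1 | vanillin (4-hydroxy-3-methoxybenzaldehyde) | COc1cc(C=O)ccc1O | starting material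
2 | 4-(tert-butyldimethylsilyloxy)-3-methoxybenzaldehyde | COc1cc(C=O)ccc1O[Si](C)(C)C(C)(C)C | intermediate
3 | 4-(tert-butyldimethylsilyloxy)-3-methoxyphenyl formate | COc1cc(OC=O)ccc1O[Si](C)(C)C(C)(C)C | intermediate
4 | 4-(tert-butyldimethylsilyloxy)-3-methoxyphenol | COc1cc(O)ccc1O[Si](C)(C)C(C)(C)C | intermediate
5 | 4-(tert-butyldimethylsilyloxy)-2-(hydroxymethyl)-5-methoxyphenol (present as its magnesium salt) | COc1cc(O)c(CO)cc1O[Si](C)(C)C(C)(C)C | intermediate
6 | 5-(tert-butyldimethylsilyloxy)-2-hydroxy-4-methoxybenzaldehyde | COc1cc(O)c(C=O)cc1O[Si](C)(C)C(C)(C)C | intermediate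
7 | 4-(tert-butyldimethylsilyloxy)-5-methoxy-2-vinylphenol | C=Cc1cc(O[Si](C)(C)C(C)(C)C)c(OC)cc1O | intermediate
8 | umbelliferone (7-hydroxy-2H-chromen-2-one) | O=c1ccc2ccc(O)cc2o1 | starting material
9 | diethyl bromomalonate | CCOC(=O)C(Br)C(=O)OCC | starting material
10 | diethyl 2-[(2-oxo-2H-chromen-7-yl)oxy]malonate | CCOC(=O)C(Oc1ccc2ccc(=O)oc2c1)C(=O)OCC | intermediate
11 | 2-[(2-oxo-2H-chromen-7-yl)oxy]malonic acid | OC(=O)C(Oc1ccc2ccc(=O)oc2c1)C(=O)O | intermediate
12 | 2-[(diethylamino)methyl]-2-[(2-oxo-2H-chromen-7-yl)oxy]malonic acid | CCN(CC)CC(Oc1ccc2ccc(=O)oc2c1)(C(=O)O)C(=O)O | intermediate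
13 | 2-[(2-oxo-2H-chromen-7-yl)oxy]acrylic acid | C=C(Oc1ccc2ccc(=O)oc2c1)C(=O)O | intermediate
14 | 4-(tert-butyldimethylsilyloxy)-5-methoxy-2-vinylphenyl 2-[(2-oxo-2H-chromen-7-yl)oxy]acrylate | C=Cc1cc(O[Si](C)(C)C(C)(C)C)c(OC)cc1OC(=O)C(=C)Oc1ccc2ccc(=O)oc2c1 | intermediate
15 | 6-(tert-butyldimethylsilyloxy)-7-methoxy-3-[(2-oxo-2H-chromen-7-yl)oxy]-2H-chromen-2-one | COc1cc2oc(=O)c(Oc3ccc4ccc(=O)oc4c3)cc2cc1O[Si](C)(C)C(C)(C)C | intermediate
16 | 6-hydroxy-7-methoxy-3-[(2-oxo-2H-chromen-7-yl)oxy]-2H-chromen-2-one | COc1cc2oc(=O)c(Oc3ccc4ccc(=O)oc4c3)cc2cc1O | target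

Total step count: 10 steps.
Longest linear sequence: 7 steps (steps 1, 2, 3, 4, 8, 9, 10); the acid branch (steps 5, 6, 7) joins at step 8.

Steps most likely to fail

Step 9 (ring-closing metathesis). The ruthenium benzylidene may fail to engage the hindered, captodative 1,1-disubstituted alkene, so that intermolecular styrene dimerisation or catalyst decay outruns ring closure. The fallback closes the same C3=C4 bond by carbonyl condensation. It sets out from aldehyde 6, with umbelliferone 8 as partner, and comes back at compound 15. Compound 8 would be O-alkylated with tert-butyl bromoacetate (K2CO3, acetone) to tert-butyl 2-[(2-oxo-2H-chromen-7-yl)oxy]acetate F1. CF3CO2H in CH2Cl2 would then give 2-[(2-oxo-2H-chromen-7-yl)oxy]acetic acid F2. DCC/DMAP esterification of the phenol of 6 would give 4-(tert-butyldimethylsilyloxy)-2-formyl-5-methoxyphenyl 2-[(2-oxo-2H-chromen-7-yl)oxy]acetate F3. DBU in MeCN should then effect the intramolecular aldol condensation and dehydration (the Perkin-type coumarin synthesis known for salicylaldehydes and aryloxyacetic acids) to give 15.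

Step 7 (decarboxylative methylenation). Plain decarboxylation of the malonic acid to the aryloxyacetic acid may outrun aminomethylation, or the amine may add to the acrylic acid and start its polymerisation. The fallback is an olefination route that sets out from umbelliferone 8 and comes back at acid 13. Rh2(OAc)4-catalysed O-H insertion of triethyl diazophosphonoacetate (toluene, 80 °C) would give ethyl 2-(diethoxyphosphoryl)-2-[(2-oxo-2H-chromen-7-yl)oxy]acetate F4. Horner-Wadsworth-Emmons olefination with aqueous formaldehyde and K2CO3 would give ethyl 2-[(2-oxo-2H-chromen-7-yl)oxy]acrylate F5. LiOH in THF/H2O at 0 °C followed by cold HCl, which also recloses any opened lactone, would deliver 13.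

Step 3 (ortho-formylation). The aryl silyl ether may be lost in the hot magnesium alkoxide/amine medium, or formylation may occur at the crowded ortho position between OH and OMe. The fallback installs the vinyl group by cross-coupling, sets out from phenol 4 and comes back at vinylphenol 7, bypassing 5 and 6. NBS in CH2Cl2 (−78 to 0 °C) should brominate ortho to the hydroxyl and para to the methoxy group to give 2-bromo-4-(tert-butyldimethylsilyloxy)-5-methoxyphenol F6. Stille coupling with tributyl(vinyl)tin and Pd(PPh3)4 in toluene at 100 °C would then give 7 under base-free conditions.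

Further compounds
F1 | step 9 | tert-butyl 2-[(2-oxo-2H-chromen-7-yl)oxy]acetate | CC(C)(C)OC(=O)COc1ccc2ccc(=O)oc2c1
F2 | step 9 | 2-[(2-oxo-2H-chromen-7-yl)oxy]acetic acid | OC(=O)COc1ccc2ccc(=O)oc2c1
F3 | step 9 | 4-(tert-butyldimethylsilyloxy)-2-formyl-5-methoxyphenyl 2-[(2-oxo-2H-chromen-7-yl)oxy]acetate | COc1cc(OC(=O)COc2ccc3ccc(=O)oc3c2)c(C=O)cc1O[Si](C)(C)C(C)(C)C
F4 | step 7 | ethyl 2-(diethoxyphosphoryl)-2-[(2-oxo-2H-chromen-7-yl)oxy]acetate | CCOC(=O)C(Oc1ccc2ccc(=O)oc2c1)P(=O)(OCC)OCC
F5 | step 7 | ethyl 2-[(2-oxo-2H-chromen-7-yl)oxy]acrylate | C=C(Oc1ccc2ccc(=O)oc2c1)C(=O)OCC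
F6 | step 3 | 2-bromo-4-(tert-butyldimethylsilyloxy)-5-methoxyphenol | COc1cc(O)c(Br)cc1O[Si](C)(C)C(C)(C)C
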